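**Assumption:** nortopsentin A has no stereocentre (it is achiral, and the 4- and 5-substituted imidazole N–H tautomers are one compound), so it is made as drawn and no stereocontrol is needed.

**Retrosynthetic overview**
- The imidazole is cut into three pieces at once (Debus–Radziszewski): C4–C5 from an indol-3-ylglyoxal, C2 from an indole-3-carbaldehyde, both nitrogens from ammonia. This replaces the usual amidine + α-haloketone condensation or stepwise cross-coupling on a haloimidazole.
- The glyoxal comes from 6-bromoindole by C3 glyoxylation with oxalyl chloride and partial reduction of the acyl chloride.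
- Ring order: both 6-bromoindole rings are bought intact with bromine already at C6; the imidazole is the only ring formed, and it is formed last.
- No protecting groups and no transition-metal catalysis, so the two aryl bromides are never at risk from cross-coupling conditions.

**Step 1**
Reactants: 1 6-bromo-1H-indole
Product: 2 2-(6-bromo-1H-indol-3-yl)-2-oxoacetyl chloride
Conditions: (COCl)2 (1.3 equiv), Et2O, 0 °C to rt, 2 h; filter the precipitate under N2
Reagents that add atoms: oxalyl chloride, O=C(Cl)C(Cl)=O
Why: Uncatalysed Friedel–Crafts C3 acylation of the free N–H indole (Speeter–Anthony glyoxylation); the deactivated product precipitates from ether and cannot react a second time.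

**Step 2**
Reactants: 2 2-(6-bromo-1H-indol-3-yl)-2-oxoacetyl chloride
Product: 3 2-(6-bromo-1H-indol-3-yl)-2-oxoacetaldehyde (may be obtained partly as its hydrate, which reacts the same way)
Conditions: Bu3SnH (1.05 equiv), EtOAc, 0 °C to rt, 3 h; triturate with hexane
Reagents that add atoms: none
Why: Tin hydride reduction of an acyl chloride to the aldehyde; the α-keto acyl chloride is by far the most reactive site, while the vinylogous-amide ketone and the aryl C–Br bond (no radical initiator, no heating) are left alone.

**Step 3**
Reactants: 3 2-(6-bromo-1H-indol-3-yl)-2-oxoacetaldehyde; 4 6-bromo-1H-indole-3-carbaldehyde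
Product: 6 nortopsentin A [2,4-bis(6-bromo-1H-indol-3-yl)-1H-imidazole], via 2H-imidazole tautomer 5 (not isolated)
Conditions: 4 (2 equiv), NH4OAc (10 equiv), MeOH, 50 °C, 30 min; then 3 in THF/MeOH added by syringe pump over 8 h, 50 °C; excess 4 recovered on chromatography
Reagents that add atoms: ammonium acetate, CC(=O)[O-].[NH4+]
Why: Debus–Radziszewski three-component imidazole synthesis, in which the 1,2-dicarbonyl of 3, aldehyde 4 and two molecules of ammonia condense to the 2H-imidazole 5, which aromatises by a 1,5-hydrogen shift; keeping 3 dilute against excess 4 suppresses the second-order self-condensation of 3 to a 2-acylimidazole, both indoles are C3-blocked so no bis(indolyl)methane forms, and no stereocentre remains in the product.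

**Compound list**
1 | 6-bromo-1H-indole | Brc1ccc2cc[nH]c2c1 | starting material
2 | 2-(6-bromo-1H-indol-3-yl)-2-oxoacetyl chloride | O=C(Cl)C(=O)c1c[nH]c2cc(Br)ccc12 | intermediate
3 | 2-(6-bromo-1H-indol-3-yl)-2-oxoacetaldehyde | O=CC(=O)c1c[nH]c2cc(Br)ccc12 | intermediate
4 | 6-bromo-1H-indole-3-carbaldehyde | O=Cc1c[nH]c2cc(Br)ccc12 | starting material
5 | 2,4-bis(6-bromo-1H-indol-3-yl)-2H-imidazole (racemic at the sp3 C2, which is lost on aromatisation; not isolated) | Brc1ccc2c(C3N=CC(=N3)c4c[nH]c5cc(Br)ccc45)c[nH]c2c1 | intermediate
6 | nortopsentin A, 2,4-bis(6-bromo-1H-indol-3-yl)-1H-imidazole (achiral) | Brc1ccc2c(-c3c[nH]c(-c4c[nH]c5cc(Br)ccc45)n3)c[nH]c2c1 | target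

**Total step count:** 3
**Longest linear sequence:** 3 steps (1 → 2 → 3 → 6); aldehyde 4 is bought.

**Steps most likely to fail, with fallbacks**

*Step 3 (highest risk).* Glyoxal 3 can self-condense with ammonia to a 2-acyl-4-indolylimidazole faster than it captures the poorly electrophilic vinylogous-formamide aldehyde 4. The fallback gives up the three-component assembly for the classical amidine + α-haloketone condensation. It sets out from 1 and 4 and comes back to the route at 6.
- Compound 1 is C3-acylated with chloroacetyl chloride and pyridine in dioxane at 60 °C to give 1-(6-bromo-1H-indol-3-yl)-2-chloroethan-1-one F1.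
- Compound 4 is heated with NH2OH·HCl and HCO2Na in HCO2H; it passes through (E)-6-bromo-1H-indole-3-carbaldehyde oxime F2 and dehydrates to 6-bromo-1H-indole-3-carbonitrile F3.
- The nitrile is aminated with the reagent from AlMe3 and NH4Cl in toluene at 80 °C to give 6-bromo-1H-indole-3-carboximidamide F4.
- F1 and F4 are condensed with KHCO3 in THF/H2O at reflux (N-alkylation, then cyclodehydration) to give 6.

*Step 2.* The reduction can over-reduce, form ester by-products, partly debrominate by a radical chain, or give a glyoxal that is hard to free of tin residues. The fallback replaces direct tin hydride reduction with a chelate-controlled Weinreb reduction. It sets out from 2 and comes back at 3.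
- Compound 2 is treated with MeNH(OMe)·HCl and pyridine in CH2Cl2 at 0 °C to give 2-(6-bromo-1H-indol-3-yl)-N-methoxy-N-methyl-2-oxoacetamide F5.
- F5 is reduced with LiAlH4 (2 equiv) in THF at −78 to −20 °C and worked up with aqueous KHSO4 to give 3. The first hydride deprotonates the indole N–H, which shuts down the already deactivated C3 ketone, so only the Weinreb amide is reduced, to its stable chelate.

*Step 1 (lowest risk).* Acid chloride 2 is moisture-sensitive, and diacylation to a bis(indolyl) diketone is possible if addition is mishandled. The fallback introduces the two carbons at the ketone oxidation level and oxidises afterwards. It sets out from 1 and comes back at 3, bypassing 2.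
- Compound 1 is acetylated at C3 with AcCl and Et2AlCl in CH2Cl2 at 0 °C to give 1-(6-bromo-1H-indol-3-yl)ethan-1-one F6.
- F6 is oxidised with SeO2 in dioxane/H2O at 100 °C (Riley oxidation of the methyl ketone) to give 3.

**Further compounds**
F1 | step 3 | 1-(6-bromo-1H-indol-3-yl)-2-chloroethan-1-one | O=C(CCl)c1c[nH]c2cc(Br)ccc12
F2 | step 3 | (E)-6-bromo-1H-indole-3-carbaldehyde oxime | O/N=C/c1c[nH]c2cc(Br)ccc12
F3 | step 3 | 6-bromo-1H-indole-3-carbonitrile | N#Cc1c[nH]c2cc(Br)ccc12
F4 | step 3 | 6-bromo-1H-indole-3-carboximidamide | NC(=N)c1c[nH]c2cc(Br)ccc12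
F5 | step 2 | 2-(6-bromo-1H-indol-3-yl)-N-methoxy-N-methyl-2-oxoacetamide | CON(C)C(=O)C(=O)c1c[nH]c2cc(Br)ccc12
F6 | step 1 | 1-(6-bromo-1H-indol-3-yl)ethan-1-one | CC(=O)c1c[nH]c2cc(Br)ccc12
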